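**Strategy.** The pyranone ring (ring C) is attached to the aromatic ring A by two bonds at neighbouring carbons, C8a–O1 and C4a–C4. The four atoms between them (O1, the phenyl-bearing C2, C3 and C4) are the backbone of an (S)-3-hydroxy-3-phenylpropanoic ester. Both aryl bonds are therefore made in one operation: an aryne spanning C4a–C8a takes up the potassium alkoxide of that ester at C8a, and the C4a carbanion acylates on the ester, closing ring C with C2 already (S) from an asymmetric hydrogenation. The aryne source is a fully substituted ortho-silylaryl triflate carrying the 7-methoxy group, a 5-benzyloxy group that steers the addition, and the side chain as a tertiary silyl ether.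

Key step: step 10

Remark: flavanone numbering (O1, C2, C3, C4, C4a, C5 to C8, C8a) is used for ring atoms. It is assumed that the (R)-SEGPHOS ruthenium catalyst reduces the aryl β-keto ester with its usual facial sense, which gives the (S)-carbinol. Bn = benzyl, TBS = tert-butyldimethylsilyl, TMS = trimethylsilyl, Tf = trifluoromethanesulfonyl.

**Step 1**
Reactants: 1 4-hydroxy-2,6-dimethoxybenzaldehyde
Product: 2 4-(benzyloxy)-2,6-dimethoxybenzaldehyde
Conditions: BnBr, K2CO3, DMF, 50 °C
Reagents that add atoms: benzyl bromide, BrCc1ccccc1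
Why: Williamson etherification of the only free phenol, which is acidified by the para formyl group, should be clean.

**Step 2**
Reactants: 2 4-(benzyloxy)-2,6-dimethoxybenzaldehyde
Product: 3 4-(benzyloxy)-2-hydroxy-6-methoxybenzaldehyde
Conditions: MgI2·OEt2 (1.2 equiv), PhMe–Et2O, 60 °C; aq. NH4Cl
Reagents that add atoms: none
Why: Chelation-controlled ether cleavage, in which magnesium held between the formyl oxygen and one ortho methoxy group lets iodide remove that methyl only, while the magnesium phenoxide chelate formed shields the second ortho ether and the unchelated para benzyl ether is not activated.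

**Step 3**
Reactants: 3 4-(benzyloxy)-2-hydroxy-6-methoxybenzaldehyde; 4 methyl (triphenylphosphoranylidene)acetate
Product: 5 methyl (2E)-3-[4-(benzyloxy)-2-hydroxy-6-methoxyphenyl]prop-2-enoate
Conditions: PhMe, 90 °C
Reagents that add atoms: none
Why: Wittig olefination with a stabilised ylide tolerates the free ortho phenol and should give the E cinnamate, whose geometry prevents lactonisation.

**Step 4**
Reactants: 5 methyl (2E)-3-[4-(benzyloxy)-2-hydroxy-6-methoxyphenyl]prop-2-enoate
Product: 6 methyl 3-[4-(benzyloxy)-2-hydroxy-6-methoxyphenyl]propanoate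
Conditions: H2 (5 bar), RhCl(PPh3)3 (2 mol %), PhMe–EtOH, 50 °C
Reagents that add atoms: none
Why: Homogeneous rhodium-catalysed hydrogenation should saturate the disubstituted cinnamate alkene without hydrogenolysing the aryl benzyl ether, which palladium on carbon would cleave.

**Step 5**
Reactants: 6 methyl 3-[4-(benzyloxy)-2-hydroxy-6-methoxyphenyl]propanoate
Product: 7 5-(benzyloxy)-2-(3-hydroxy-3-methylbutyl)-3-methoxyphenol
Conditions: MeMgBr (4 equiv), THF, 0 °C → rt; aq. NH4Cl
Reagents that add atoms: methylmagnesium bromide, C[Mg]Br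
Why: Double Grignard addition to the ester (or to any dihydrocoumarin formed from it in the flask, which converges on the same product) should give the tertiary alcohol, and the neutral quench avoids acid-induced closure to a chroman.

**Step 6**
Reactants: 7 5-(benzyloxy)-2-(3-hydroxy-3-methylbutyl)-3-methoxyphenol
Product: 8 5-(benzyloxy)-2-(3-hydroxy-3-methylbutyl)-3-methoxyphenyl propan-2-ylcarbamate
Conditions: i-PrNCO (1.2 equiv), Et3N (0.2 equiv), CH2Cl2, rt
Reagents that add atoms: isopropyl isocyanate, CC(C)N=C=O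
Why: Amine-catalysed carbamoylation of a phenol by an isocyanate is much faster than addition of the hindered tertiary alcohol, so only the aryl carbamate should form.

**Step 7**
Reactants: 8 5-(benzyloxy)-2-(3-hydroxy-3-methylbutyl)-3-methoxyphenyl propan-2-ylcarbamate
Product: 12 3-(benzyloxy)-6-[3-(tert-butyldimethylsilyloxy)-3-methylbutyl]-5-methoxy-2-(trimethylsilyl)phenyl propan-2-ylcarbamate, via N-silyl O-silyl carbamate 9 (not isolated), via aryllithium 10 (not isolated), via N-silyl C-silyl carbamate 11 (not isolated)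
Conditions: TBSOTf (2.2 equiv), TMEDA, Et2O, 0 °C → rt; n-BuLi (3.3 equiv), TMEDA, −78 °C; TMSCl, −78 °C → rt; aq. NH4Cl
Reagents that add atoms: tert-butyldimethylsilyl trifluoromethanesulfonate, CC(C)(C)[Si](C)(C)OS(=O)(=O)C(F)(F)F; chlorotrimethylsilane, C[Si](C)(C)Cl
Why: Directed ortho-metalation, in which TBSOTf first silylates the tertiary alcohol (kept from here on) and the carbamate nitrogen (lost on work-up), so that n-BuLi should remove the one ring hydrogen flanked by the carbamate and the benzyloxy group and TMSCl traps the aryllithium.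

**Step 8**
Reactants: 12 3-(benzyloxy)-6-[3-(tert-butyldimethylsilyloxy)-3-methylbutyl]-5-methoxy-2-(trimethylsilyl)phenyl propan-2-ylcarbamate
Product: 14 3-(benzyloxy)-6-[3-(tert-butyldimethylsilyloxy)-3-methylbutyl]-5-methoxy-2-(trimethylsilyl)phenyl trifluoromethanesulfonate, via silyl phenol 13 (not isolated)
Conditions: Et2NH, DBU, MeCN, 40 °C; then PhNTf2, rt
Reagents that add atoms: N-phenylbis(trifluoromethanesulfonimide), O=S(=O)(N(c1ccccc1)S(=O)(=O)C(F)(F)F)C(F)(F)F
Why: DBU deprotonates the carbamate N–H and triggers E1cB loss of isopropyl isocyanate, which diethylamine scavenges as a urea, and the phenoxide set free is triflated in the same flask, the usual end of an ortho-silylaryl triflate synthesis.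

**Step 9**
Reactants: 15 methyl 3-oxo-3-phenylpropanoate
Product: 16 methyl (3S)-3-hydroxy-3-phenylpropanoate
Conditions: H2 (30 bar), [RuCl(p-cymene)((R)-SEGPHOS)]Cl (0.5 mol %), MeOH, 60 °C
Reagents that add atoms: none
Why: Noyori-type asymmetric hydrogenation of a β-keto ester, in which the substrate chelates ruthenium through both carbonyl groups and the (R)-configured biaryl diphosphine directs hydride to the ketone face that gives the (S)-carbinol, whose enantiomeric purity would be checked by chiral HPLC before use.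

**Step 10**
Reactants: 14 3-(benzyloxy)-6-[3-(tert-butyldimethylsilyloxy)-3-methylbutyl]-5-methoxy-2-(trimethylsilyl)phenyl trifluoromethanesulfonate; 16 methyl (3S)-3-hydroxy-3-phenylpropanoate
Product: 20 (2S)-5-(benzyloxy)-8-[3-(tert-butyldimethylsilyloxy)-3-methylbutyl]-7-methoxy-2-phenyl-2,3-dihydro-4H-chromen-4-one, via potassium alkoxide 17 (not isolated), via aryne 18 (not isolated), via aryl anion 19 (not isolated)
Conditions: 16 (1.2 equiv), KH (1.2 equiv), THF, 0 °C; then 14 (1.0 equiv), KF (2 equiv), 18-crown-6 (3 equiv), THF, 0 °C → rt; AcOH, 0 °C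
Reagents that add atoms: none
Why: Proposed new method: fluoride attacks the trimethylsilyl group of 14 and triflate leaves to give aryne 18, the oxygen of alkoxide 17 adds at C8a (O1–C8a), and the C4a carbanion 19 attacks the tethered methyl ester and expels methoxide (C4–C4a). The closest known reaction type is the fluoride-triggered insertion–acyl transfer of arynes with ortho-hydroxyaryl esters that gives xanthones, extended here from a phenoxide to an aliphatic β-alkoxide, with Parham-type cycloacylation as the model for the ketone-forming half. Ring C closes by a 6-exo-trig acyl substitution. No stereocentre is created, since C2 and its four bonds are untouched and the (S) configuration of 16 passes into 20. The selectivity needed, oxygen to C8a and not to C4a, is secured by the C5 benzyloxy group, whose inductive pull distorts the aryne and stabilises charge at C4a, and is reinforced by the C8 alkyl group, next to which negative charge is less stable. Acylation must outrun protonation, which the absence of any O–H or N–H donor (alkoxide pre-formed with KH, hydrogen vented, aprotic solvent) and the six-membered transition state are meant to ensure.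

**Step 11**
Reactants: 20 (2S)-5-(benzyloxy)-8-[3-(tert-butyldimethylsilyloxy)-3-methylbutyl]-7-methoxy-2-phenyl-2,3-dihydro-4H-chromen-4-one
Product: 21 (2S)-8-[3-(tert-butyldimethylsilyloxy)-3-methylbutyl]-5-hydroxy-7-methoxy-2-phenyl-2,3-dihydro-4H-chromen-4-one
Conditions: H2 (1 atm), 10% Pd/C, EtOAc, rt
Reagents that add atoms: none
Why: Catalytic hydrogenolysis should cleave the aryl benzyl ether under neutral conditions that cannot epimerise C2, and the hydrogen-bonded 5-hydroxy ketone and the cyclic C2–O1 ether are expected to survive if the reaction is stopped after one equivalent of hydrogen.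

**Step 12**
Reactants: 21 (2S)-8-[3-(tert-butyldimethylsilyloxy)-3-methylbutyl]-5-hydroxy-7-methoxy-2-phenyl-2,3-dihydro-4H-chromen-4-one
Product: 22 (2S)-5-hydroxy-8-(3-hydroxy-3-methylbutyl)-7-methoxy-2-phenyl-2,3-dihydro-4H-chromen-4-one
Conditions: HF·pyridine, pyridine, THF, 0 °C → rt
Reagents that add atoms: none
Why: Fluoride-mediated desilylation under mildly acidic, non-basic conditions should free the tertiary alcohol without opening ring C by a retro-oxa-Michael pathway, so C2 stays (S).

**Compound list**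

1 | 4-hydroxy-2,6-dimethoxybenzaldehyde | COc1cc(O)cc(OC)c1C=O | starting material
2 | 4-(benzyloxy)-2,6-dimethoxybenzaldehyde | COc1cc(OCc2ccccc2)cc(OC)c1C=O | intermediate
3 | 4-(benzyloxy)-2-hydroxy-6-methoxybenzaldehyde | COc1cc(OCc2ccccc2)cc(O)c1C=O | intermediate
4 | methyl (triphenylphosphoranylidene)acetate | COC(=O)C=P(c1ccccc1)(c1ccccc1)c1ccccc1 | starting material
5 | methyl (2E)-3-[4-(benzyloxy)-2-hydroxy-6-methoxyphenyl]prop-2-enoate | COC(=O)/C=C/c1c(O)cc(OCc2ccccc2)cc1OC | intermediate
6 | methyl 3-[4-(benzyloxy)-2-hydroxy-6-methoxyphenyl]propanoate | COC(=O)CCc1c(O)cc(OCc2ccccc2)cc1OC | intermediate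
7 | 5-(benzyloxy)-2-(3-hydroxy-3-methylbutyl)-3-methoxyphenol | COc1cc(OCc2ccccc2)cc(O)c1CCC(C)(C)O | intermediate
8 | 5-(benzyloxy)-2-(3-hydroxy-3-methylbutyl)-3-methoxyphenyl propan-2-ylcarbamate | COc1cc(OCc2ccccc2)cc(OC(=O)NC(C)C)c1CCC(C)(C)O | intermediate
9 | 5-(benzyloxy)-2-[3-(tert-butyldimethylsilyloxy)-3-methylbutyl]-3-methoxyphenyl N-(tert-butyldimethylsilyl)-N-(propan-2-yl)carbamate | COc1cc(OCc2ccccc2)cc(OC(=O)N(C(C)C)[Si](C)(C)C(C)(C)C)c1CCC(C)(C)O[Si](C)(C)C(C)(C)C | intermediate
10 | {6-(benzyloxy)-3-[3-(tert-butyldimethylsilyloxy)-3-methylbutyl]-2-{[(tert-butyldimethylsilyl)(propan-2-yl)carbamoyl]oxy}-4-methoxyphenyl}lithium | COc1cc(OCc2ccccc2)c([Li])c(OC(=O)N(C(C)C)[Si](C)(C)C(C)(C)C)c1CCC(C)(C)O[Si](C)(C)C(C)(C)C | intermediate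
11 | 3-(benzyloxy)-6-[3-(tert-butyldimethylsilyloxy)-3-methylbutyl]-5-methoxy-2-(trimethylsilyl)phenyl N-(tert-butyldimethylsilyl)-N-(propan-2-yl)carbamate | COc1cc(OCc2ccccc2)c([Si](C)(C)C)c(OC(=O)N(C(C)C)[Si](C)(C)C(C)(C)C)c1CCC(C)(C)O[Si](C)(C)C(C)(C)C | intermediate
12 | 3-(benzyloxy)-6-[3-(tert-butyldimethylsilyloxy)-3-methylbutyl]-5-methoxy-2-(trimethylsilyl)phenyl propan-2-ylcarbamate | COc1cc(OCc2ccccc2)c([Si](C)(C)C)c(OC(=O)NC(C)C)c1CCC(C)(C)O[Si](C)(C)C(C)(C)C | intermediate
13 | 3-(benzyloxy)-6-[3-(tert-butyldimethylsilyloxy)-3-methylbutyl]-5-methoxy-2-(trimethylsilyl)phenol | COc1cc(OCc2ccccc2)c([Si](C)(C)C)c(O)c1CCC(C)(C)O[Si](C)(C)C(C)(C)C | intermediate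
14 | 3-(benzyloxy)-6-[3-(tert-butyldimethylsilyloxy)-3-methylbutyl]-5-methoxy-2-(trimethylsilyl)phenyl trifluoromethanesulfonate | COc1cc(OCc2ccccc2)c([Si](C)(C)C)c(OS(=O)(=O)C(F)(F)F)c1CCC(C)(C)O[Si](C)(C)C(C)(C)C | intermediate
15 | methyl 3-oxo-3-phenylpropanoate (methyl benzoylacetate) | COC(=O)CC(=O)c1ccccc1 | starting material
16 | methyl (3S)-3-hydroxy-3-phenylpropanoate | COC(=O)C[C@H](O)c1ccccc1 | intermediate
17 | potassium (1S)-3-methoxy-3-oxo-1-phenylpropan-1-olate | COC(=O)C[C@H]([O-])c1ccccc1.[K+] | intermediate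
18 | 3-(benzyloxy)-6-[3-(tert-butyldimethylsilyloxy)-3-methylbutyl]-5-methoxy-1,2-didehydrobenzene | COC1=C(CCC(C)(C)O[Si](C)(C)C(C)(C)C)C#CC(OCc2ccccc2)=C1 | intermediate
19 | methyl (3S)-3-{5-(benzyloxy)-2-[3-(tert-butyldimethylsilyloxy)-3-methylbutyl]-3-methoxy-6-potassiophenoxy}-3-phenylpropanoate | COC(=O)C[C@H](Oc1c(CCC(C)(C)O[Si](C)(C)C(C)(C)C)c(OC)cc(OCc2ccccc2)c1[K])c1ccccc1 | intermediate
20 | (2S)-5-(benzyloxy)-8-[3-(tert-butyldimethylsilyloxy)-3-methylbutyl]-7-methoxy-2-phenyl-2,3-dihydro-4H-chromen-4-one | COc1cc(OCc2ccccc2)c2c(c1CCC(C)(C)O[Si](C)(C)C(C)(C)C)O[C@H](c1ccccc1)CC2=O | intermediate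
21 | (2S)-8-[3-(tert-butyldimethylsilyloxy)-3-methylbutyl]-5-hydroxy-7-methoxy-2-phenyl-2,3-dihydro-4H-chromen-4-one | COc1cc(O)c2c(c1CCC(C)(C)O[Si](C)(C)C(C)(C)C)O[C@H](c1ccccc1)CC2=O | intermediate
22 | (2S)-5-hydroxy-8-(3-hydroxy-3-methylbutyl)-7-methoxy-2-phenyl-2,3-dihydro-4H-chromen-4-one | COc1cc(O)c2c(c1CCC(C)(C)O)O[C@H](c1ccccc1)CC2=O | target

**Step count.** Total: 12 steps. Longest linear sequence: 11 steps (steps 1 to 8, then 10 to 12); step 9 is a one-step side branch.

**Steps most likely to fail**

Step 10. The alkoxide may strip the silyl or triflyl group from 14, fragment by retro-aldol, or be kept from C8a by the neighbouring side chain. The aryl anion may be protonated before it acylates. The methoxide released may open ring C by retro-oxa-Michael reaction and erode the configuration at C2. The fallback leaves the aryne approach and closes ring C by asymmetric 1,4-arylation of a chromone, all by known reaction types. It sets out from carbamate 8, which is silylated and ortho-lithiated as in step 7 (through 9 to 10). Quenching with N-methoxy-N-methylacetamide in place of TMSCl should give the N-silyl acetyl carbamate F1 and, after aqueous work-up, the ortho-acetyl carbamate F2. Et2NH and DBU in MeCN would free the 2-hydroxyacetophenone F3. Me2NCH(OMe)2 at 90 °C should give the enaminone F4, which closes to the chromone F5 in warm AcOH. Phenylboronic acid with Pd(OCOCF3)2, the t-BuPyOx enantiomer that leads to the 2S series (expected to be the R ligand), NH4PF6 and water in 1,2-dichloroethane at 60 °C would then add phenyl to C2 and return to the route at 20.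

Step 7. n-BuLi may deprotonate the benzylic CH2 of the benzyl ether (followed by Wittig rearrangement) or the ring carbon between the two ether oxygens, and silylation of the tertiary alcohol may be incomplete. The fallback makes the aryl–silicon bond by halogen–metal exchange and retro-Brook rearrangement instead of deprotonation. It sets out from phenol 7. NBS with catalytic i-Pr2NH in CH2Cl2 (amine-mediated ortho-bromination, only one ortho position being free) should give the bromophenol F6. TBSOTf and 2,6-lutidine would give the bis-silyl ether F7, and K2CO3 in MeOH should cleave only the aryl silyl ether to give the bromophenol silyl ether F8. HMDS would give the aryl trimethylsilyl ether F9. n-BuLi in THF at −78 °C should give the aryllithium F10 by bromine–lithium exchange, and its silicon migrates from oxygen to carbon to give the lithium salt of 13, where the route is rejoined; Tf2O then gives 14.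

Step 2. The Lewis acid may remove both ortho methyl groups or attack the benzyl ether. The fallback reverses the order, so that chelation-controlled demethylation is done before any benzyl group is present and the benzyl group is then placed by hydrogen-bond-controlled alkylation. It sets out from 1: BCl3 in CH2Cl2 (−78 → 0 °C) should give 2,4-dihydroxy-6-methoxybenzaldehyde F11. BnBr and KHCO3 in MeCN at 60 °C would then alkylate only the 4-hydroxyl, the 2-hydroxyl being held in a hydrogen bond to the formyl group, and return to the route at 3.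

**Further compounds**

F1 | step 10 | 2-acetyl-3-(benzyloxy)-6-[3-(tert-butyldimethylsilyloxy)-3-methylbutyl]-5-methoxyphenyl N-(tert-butyldimethylsilyl)-N-(propan-2-yl)carbamate | COc1cc(OCc2ccccc2)c(C(C)=O)c(OC(=O)N(C(C)C)[Si](C)(C)C(C)(C)C)c1CCC(C)(C)O[Si](C)(C)C(C)(C)C
F2 | step 10 | 2-acetyl-3-(benzyloxy)-6-[3-(tert-butyldimethylsilyloxy)-3-methylbutyl]-5-methoxyphenyl propan-2-ylcarbamate | COc1cc(OCc2ccccc2)c(C(C)=O)c(OC(=O)NC(C)C)c1CCC(C)(C)O[Si](C)(C)C(C)(C)C
F3 | step 10 | 1-{6-(benzyloxy)-3-[3-(tert-butyldimethylsilyloxy)-3-methylbutyl]-2-hydroxy-4-methoxyphenyl}ethan-1-one | COc1cc(OCc2ccccc2)c(C(C)=O)c(O)c1CCC(C)(C)O[Si](C)(C)C(C)(C)C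
F4 | step 10 | (2E)-1-{6-(benzyloxy)-3-[3-(tert-butyldimethylsilyloxy)-3-methylbutyl]-2-hydroxy-4-methoxyphenyl}-3-(dimethylamino)prop-2-en-1-one | COc1cc(OCc2ccccc2)c(C(=O)/C=C/N(C)C)c(O)c1CCC(C)(C)O[Si](C)(C)C(C)(C)C
F5 | step 10 | 5-(benzyloxy)-8-[3-(tert-butyldimethylsilyloxy)-3-methylbutyl]-7-methoxy-4H-chromen-4-one | COc1cc(OCc2ccccc2)c2c(c1CCC(C)(C)O[Si](C)(C)C(C)(C)C)OC=CC2=O
F6 | step 7 | 3-(benzyloxy)-2-bromo-6-(3-hydroxy-3-methylbutyl)-5-methoxyphenol | COc1cc(OCc2ccccc2)c(Br)c(O)c1CCC(C)(C)O
F7 | step 7 | {3-(benzyloxy)-2-bromo-6-[3-(tert-butyldimethylsilyloxy)-3-methylbutyl]-5-methoxyphenoxy}(tert-butyl)dimethylsilane | COc1cc(OCc2ccccc2)c(Br)c(O[Si](C)(C)C(C)(C)C)c1CCC(C)(C)O[Si](C)(C)C(C)(C)C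
F8 | step 7 | 3-(benzyloxy)-2-bromo-6-[3-(tert-butyldimethylsilyloxy)-3-methylbutyl]-5-methoxyphenol | COc1cc(OCc2ccccc2)c(Br)c(O)c1CCC(C)(C)O[Si](C)(C)C(C)(C)C
F9 | step 7 | {3-(benzyloxy)-2-bromo-6-[3-(tert-butyldimethylsilyloxy)-3-methylbutyl]-5-methoxyphenoxy}trimethylsilane | COc1cc(OCc2ccccc2)c(Br)c(O[Si](C)(C)C)c1CCC(C)(C)O[Si](C)(C)C(C)(C)C
F10 | step 7 | {6-(benzyloxy)-3-[3-(tert-butyldimethylsilyloxy)-3-methylbutyl]-4-methoxy-2-(trimethylsilyloxy)phenyl}lithium | COc1cc(OCc2ccccc2)c([Li])c(O[Si](C)(C)C)c1CCC(C)(C)O[Si](C)(C)C(C)(C)C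
F11 | step 2 | 2,4-dihydroxy-6-methoxybenzaldehyde | COc1cc(O)cc(O)c1C=O
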